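**Plan**

1. Retrosynthetic cuts, in order: C14–OOH back to C14–OH (invertive perhydrolysis); the ring bond C1–C14 (alkenyl–chromium plus aldehyde); the lactone O–C10 bond and both oxiranes back to an E,E-diene acid; then C3–C4 (Negishi), C12–C13 ([3,3]) and C10–C11 (Grignard) back to a limonene-derived keto aldehyde.
2. Forward: both arms are grown on the C8 stereocentre; one double epoxidation gives the 4,5-oxirane and, by carboxylate opening of the 10,11-oxirane, the δ-lactone; the 14-membered carbocycle is closed after these rings, and the hydroperoxide is entered last.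
3. Enabling feature: in the 14-membered ring the O-bearing C14 is bonded to C1, which carries the exocyclic methylene (a 2-methylene carbinol, the retron of an alkenylmetal/aldehyde addition); the two chains leave the δ-lactone ring at C8 and C10 cis-diequatorial, so both chain ends point to the same side.
4. Stereochemistry: C8 from (R)-limonene; C4, C5, C10, C11 from one ent-Shi epoxidation (C10 inverted on lactonisation); Cα by equilibration to the all-equatorial lactone; C14 by a chiral chromium ligand, then inverted by SN2.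

Key step: step 16

**Remarks on the chemistry (assumptions)**

- Locants used throughout: the 14-membered carbocycle is numbered C1 (carbon bearing =CH2), C2, C3, C4 (oxirane CH), C5 (oxirane C–Me), C6, C7, C8 (lactone β-carbon), C9, C10 (lactone O–CH), C11 (C(Me)OH), C12, C13, C14 (C–OOH); Cα is the lactone CH(Me). The open-chain precursors keep these locants. In these locants the target is 4S,5S,8R,10R,11S,14R,αS.
- Commercial (+)-limonene 1,2-oxide is taken as the 4R cis/trans mixture; both isomers converge in step 1.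
- Hydroboration in step 10 is expected to give both Cα epimers without control; compounds 16–20 are carried as that mixture (Cα left open in their SMILES) and are funnelled to one epimer in step 13.

**Route**

Step 1
Reactants: 1 (4R)-limonene 1,2-oxide
Product: 2 (3R)-6-oxo-3-(prop-1-en-2-yl)heptanal
Conditions: H5IO6 (1.2 equiv), THF–H2O, 0 °C → rt
Reagents that add atoms: water, O
Why: Acid-mediated oxirane hydrolysis followed by Malaprade glycol cleavage opens the ring between the two oxirane carbons from either epoxide diastereomer and leaves the limonene stereocentre (future C8) untouched.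

Step 2
Reactants: 2 (3R)-6-oxo-3-(prop-1-en-2-yl)heptanal
Product: 3 (5R)-7,7-dimethoxy-5-(prop-1-en-2-yl)heptan-2-one
Conditions: HC(OMe)3, MeOH, CeCl3·7H2O (cat.), rt
Reagents that add atoms: trimethyl orthoformate, COC(OC)OC; methanol, CO
Why: Luche-type chemoselective acetalisation, in which the aldehyde forms its dimethyl acetal much faster than the methyl ketone.

Step 3
Reactants: 3 (5R)-7,7-dimethoxy-5-(prop-1-en-2-yl)heptan-2-one
Product: 5 (5R)-7,7-dimethoxy-5-(prop-1-en-2-yl)hept-1-yne, via enol phosphate 4 (not isolated)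
Conditions: LDA (1.05 equiv), THF, −78 °C; ClP(O)(OEt)2; then LDA (2.3 equiv), −78 °C → rt
Reagents that add atoms: none
Why: Negishi conversion of a methyl ketone into a terminal alkyne by kinetic enolisation on the methyl side, O-phosphorylation and base-induced elimination, so the former ketone methyl becomes C4.

Step 4
Reactants: 5 (5R)-7,7-dimethoxy-5-(prop-1-en-2-yl)hept-1-yne
Product: 7 (1E,5R)-1-iodo-7,7-dimethoxy-2-methyl-5-(prop-1-en-2-yl)hept-1-ene, via alkenylalane 6 (not isolated)
Conditions: Me3Al (2.5 equiv), Cp2ZrCl2 (0.25 equiv), H2O (1.2 equiv), CH2Cl2, −25 °C; then I2, THF, −25 → 0 °C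
Reagents that add atoms: trimethylaluminium, C[Al](C)C; iodine, II
Why: Zirconium-catalysed syn-methylalumination (Negishi carboalumination, water-accelerated low-temperature variant to spare the acetal) puts Me on C5 and Al on C4, and iodinolysis with retention should give the E-alkenyl iodide that fixes the C4=C5 geometry.

Step 5
Reactants: 8 3-bromobut-3-en-1-ol
Product: 9 2-bromo-4-iodobut-1-ene
Conditions: I2, PPh3, imidazole, CH2Cl2, 0 °C
Reagents that add atoms: iodine, II
Why: Appel-type (Garegg–Samuelsson) conversion of the primary alcohol into the iodide, to which the 2-bromoalkene is inert.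

Step 6
Reactants: 7 (1E,5R)-1-iodo-7,7-dimethoxy-2-methyl-5-(prop-1-en-2-yl)hept-1-ene; 9 2-bromo-4-iodobut-1-ene
Product: 11 (5E,9R)-2-bromo-11,11-dimethoxy-6-methyl-9-(prop-1-en-2-yl)undeca-1,5-diene, via alkylzinc iodide 10 (not isolated)
Conditions: 9, Zn dust, LiCl, THF, 35 °C; then 7, Pd(PPh3)4 (5 mol%), THF, 40 °C
Reagents that add atoms: none
Why: Negishi sp2–sp3 cross-coupling, in which Pd(0) inserts into the alkenyl C–I bond in preference to the 2-bromoalkene and couples with retention, so the E geometry of step 4 is kept and C3–C1 arrive with the bromoalkene in place.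

Step 7
Reactants: 11 (5E,9R)-2-bromo-11,11-dimethoxy-6-methyl-9-(prop-1-en-2-yl)undeca-1,5-diene
Product: 12 (3R,6E)-10-bromo-6-methyl-3-(prop-1-en-2-yl)undeca-6,10-dienal
Conditions: PPTS (cat.), acetone–H2O, 50 °C
Reagents that add atoms: water, O
Why: Mild acid hydrolysis of the dimethyl acetal, which the alkenes and the alkenyl bromide tolerate.

Step 8
Reactants: 12 (3R,6E)-10-bromo-6-methyl-3-(prop-1-en-2-yl)undeca-6,10-dienal
Product: 13 (3RS,5R,8E)-12-bromo-2,8-dimethyl-5-(prop-1-en-2-yl)trideca-1,8,12-trien-3-ol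
Conditions: isopropenylmagnesium bromide (1.3 equiv), THF, −78 → −20 °C; aq. NH4Cl
Reagents that add atoms: isopropenylmagnesium bromide, C=C(C)[Mg]Br
Why: Grignard 1,2-addition brings in C11, its methyl and C12; the carbinol centre forms without control, which does not matter because step 9 destroys it.

Step 9
Reactants: 13 (3RS,5R,8E)-12-bromo-2,8-dimethyl-5-(prop-1-en-2-yl)trideca-1,8,12-trien-3-ol
Product: 15 (4E,7R,10E)-14-bromo-N,N,4,10-tetramethyl-7-(prop-1-en-2-yl)pentadeca-4,10,14-trienamide, via ketene N,O-acetal 14 (not isolated)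
Conditions: MeC(OMe)2NMe2 (4 equiv), xylenes, 140 °C
Reagents that add atoms: N,N-dimethylacetamide dimethyl acetal, COC(C)(OC)N(C)C
Why: Eschenmoser–Claisen rearrangement through a chair transition state with the C9 substituent equatorial should give the E-trisubstituted C10=C11 alkene from both carbinol epimers (stereoconvergent) and delivers C13/C14 as an amide that survives to step 15.

Step 10
Reactants: 15 (4E,7R,10E)-14-bromo-N,N,4,10-tetramethyl-7-(prop-1-en-2-yl)pentadeca-4,10,14-trienamide
Product: 17 (4E,7R,10E)-14-bromo-7-[(2RS)-1-hydroxypropan-2-yl]-N,N,4,10-tetramethylpentadeca-4,10,14-trienamide, via B-alkyl-9-BBN adduct 16 (not isolated)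
Conditions: 9-BBN (1.15 equiv), THF, 0 °C → rt; then 3 M NaOH, 30% H2O2, 0 °C → rt
Reagents that add atoms: hydrogen peroxide, OO
Why: Anti-Markovnikov hydroboration–oxidation, in which 9-BBN should prefer the unhindered 1,1-disubstituted isopropenyl group over the two trisubstituted alkenes and the inductively deactivated 2-bromoalkene; Cα forms without control and is corrected in step 13.

Step 11
Reactants: 17 (4E,7R,10E)-14-bromo-7-[(2RS)-1-hydroxypropan-2-yl]-N,N,4,10-tetramethylpentadeca-4,10,14-trienamide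
Product: 18 (2RS)-2-[(4E,7R,10E)-14-bromo-1-(dimethylamino)-4,10-dimethyl-1-oxopentadeca-4,10,14-trien-7-yl]propanoic acid
Conditions: TEMPO (0.2 equiv), PhI(OAc)2 (2.4 equiv), MeCN–pH 7 buffer, rt
Reagents that add atoms: water, O
Why: Oxoammonium (TEMPO/BAIB) oxidation of the primary alcohol through the aldehyde hydrate to the acid, a method that leaves trisubstituted alkenes, amide and alkenyl bromide alone.

Step 12
Reactants: 18 (2RS)-2-[(4E,7R,10E)-14-bromo-1-(dimethylamino)-4,10-dimethyl-1-oxopentadeca-4,10,14-trien-7-yl]propanoic acid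
Product: 20 (4S)-4-[(2R,4R,5RS)-4-{2-[(2S,3S)-3-(3-bromobut-3-en-1-yl)-2-methyloxiran-2-yl]ethyl}-5-methyl-6-oxooxan-2-yl]-4-hydroxy-N,N-dimethylpentanamide, via bis-epoxy acid 19 (not isolated)
Conditions: ent-Shi ketone (0.6 equiv), Oxone, K2CO3, Bu4NHSO4 (cat.), MeCN–DMM–aq. borate buffer (pH 10.5), 0 °C; then 40 °C; then acidify to pH 4 at 0 °C
Reagents that add atoms: potassium peroxymonosulfate (Oxone), [K+].[O-]S(=O)(=O)OO
Why: Shi epoxidation (chiral dioxirane, spiro transition state) should give the S,S-oxirane at both E-trisubstituted alkenes under reagent control, while the electron-poor 2-bromoalkene is left alone; the carboxylate then opens only the nearby 10,11-oxirane in a 6-exo-tet SN2 at the less substituted C10 with inversion (10S → 10R), which leaves the 11S tertiary alcohol and the 4S,5S-oxirane.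

Step 13
Reactants: 20 (4S)-4-[(2R,4R,5RS)-4-{2-[(2S,3S)-3-(3-bromobut-3-en-1-yl)-2-methyloxiran-2-yl]ethyl}-5-methyl-6-oxooxan-2-yl]-4-hydroxy-N,N-dimethylpentanamide
Product: 21 (4S)-4-[(2R,4R,5S)-4-{2-[(2S,3S)-3-(3-bromobut-3-en-1-yl)-2-methyloxiran-2-yl]ethyl}-5-methyl-6-oxooxan-2-yl]-4-hydroxy-N,N-dimethylpentanamide
Conditions: KOtBu (0.3 equiv), t-BuOH–THF, 0 °C → rt; AcOH quench
Reagents that add atoms: none
Why: Base-catalysed epimerisation through the lactone enolate is a dynamic, stereoconvergent step that should funnel both Cα epimers into the thermodynamically preferred lactone with the α-methyl trans to the C8 chain and all three ring substituents equatorial.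

Step 14
Reactants: 21 (4S)-4-[(2R,4R,5S)-4-{2-[(2S,3S)-3-(3-bromobut-3-en-1-yl)-2-methyloxiran-2-yl]ethyl}-5-methyl-6-oxooxan-2-yl]-4-hydroxy-N,N-dimethylpentanamide
Product: 22 (4S)-4-[(2R,4R,5S)-4-{2-[(2S,3S)-3-(3-bromobut-3-en-1-yl)-2-methyloxiran-2-yl]ethyl}-5-methyl-6-oxooxan-2-yl]-N,N-dimethyl-4-[(triethylsilyl)oxy]pentanamide
Conditions: TESOTf (1.5 equiv), 2,6-lutidine (3 equiv), CH2Cl2, −78 → −40 °C
Reagents that add atoms: triethylsilyl triflate, CC[Si](CC)(CC)OS(=O)(=O)C(F)(F)F
Why: Silyl triflate silylation of the tertiary C11 alcohol, needed so that it cannot form a lactol with the C14 aldehyde (steps 15–16) or a tetrahydrofuran by attack on the C14 mesylate (step 17).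

Step 15
Reactants: 22 (4S)-4-[(2R,4R,5S)-4-{2-[(2S,3S)-3-(3-bromobut-3-en-1-yl)-2-methyloxiran-2-yl]ethyl}-5-methyl-6-oxooxan-2-yl]-N,N-dimethyl-4-[(triethylsilyl)oxy]pentanamide
Product: 24 (4S)-4-[(2R,4R,5S)-4-{2-[(2S,3S)-3-(3-bromobut-3-en-1-yl)-2-methyloxiran-2-yl]ethyl}-5-methyl-6-oxooxan-2-yl]-4-[(triethylsilyl)oxy]pentanal, via zirconated hemiaminal 23 (not isolated)
Conditions: Cp2Zr(H)Cl (1.6 equiv), THF, rt, 20 min; then H2O/silica gel
Reagents that add atoms: none
Why: Schwartz-reagent reduction of a tertiary amide (Georg protocol) adds hydride to the amide carbonyl to give a tetrahedral adduct that is stable until work-up, so the aldehyde is released without over-reduction, and lactone, oxirane and the hindered 2-bromoalkene should react far more slowly.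

Step 16
Reactants: 24 (4S)-4-[(2R,4R,5S)-4-{2-[(2S,3S)-3-(3-bromobut-3-en-1-yl)-2-methyloxiran-2-yl]ethyl}-5-methyl-6-oxooxan-2-yl]-4-[(triethylsilyl)oxy]pentanal
Product: 25 macrocyclic allylic alcohol (4S,5S,8R,10R,11S,14S,αS): 14-membered carbocycle with 1-methylene 4,5-oxirane 8,10-fused δ-lactone 11-OTES 14-OH
Conditions: CrCl2 (6 equiv), Kishi-type chiral oxazoline–sulfonamide ligand (7 equiv, the antipode that gives 14S), Et3N, NiCl2·(2,9-dimethyl-1,10-phenanthroline) (0.3 equiv), THF–MeCN, rt, slow addition of 24 to a final concentration of about 2 mM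
Reagents that add atoms: none
Why: Ni(0) inserts into the C1–Br bond, the alkenyl group is passed to Cr(III), and the alkenylchromium adds to the C14 aldehyde (Nozaki–Hiyama–Kishi reaction in its ligand-controlled macrocyclising form, the closest precedent being Ni/Cr closures of large carbocycles and macrolides with chiral sulfonamide ligands). The 14-membered carbocycle closes in a 14-exo-trig mode (C1 nucleophile onto the exocyclic C14=O); no other ring forms in this step, and lactone and oxirane are already present. The new stereocentre C14 is set by the chiral ligand on chromium (reagent control), chosen to give the 14S carbinol required for the invertive peroxide entry. The step needs chemoselectivity for the aldehyde over lactone, oxirane and silyl ether, which the weakly basic, aldehyde-specific organochromium(III) reagent should secure. It also needs ring closure to beat oligomerisation, which slow addition at high dilution and the cis-diequatorial arms on the δ-lactone should favour. The exocyclic C1=CH2 comes directly from the 2-bromoalkene, so no separate olefination is needed.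

Step 17
Reactants: 25 macrocyclic allylic alcohol (4S,5S,8R,10R,11S,14S,αS)
Product: 27 macrocyclic hydroperoxide TES ether (4S,5S,8R,10R,11S,14R,αS), via mesylate 26 (not isolated)
Conditions: MsCl (1.3 equiv), Et3N (3 equiv), CH2Cl2, −40 °C; then anhydrous H2O2 in Et2O (20 equiv), −40 → 0 °C
Reagents that add atoms: hydrogen peroxide, OO
Why: Perhydrolysis of a secondary allylic sulfonate (Williams–Mosher/Corey type), in which the α-effect nucleophile H2O2, activated by the amine, should displace the mesylate by SN2 with inversion (14S → 14R), low temperature disfavouring SN2′ attack at the methylene terminus and elimination.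

Step 18
Reactants: 27 macrocyclic hydroperoxide TES ether (4S,5S,8R,10R,11S,14R,αS)
Product: 28 target hydroperoxide (4S,5S,8R,10R,11S,14R,αS)
Conditions: HF·pyridine, pyridine, THF, 0 °C → rt
Reagents that add atoms: none
Why: Buffered fluoride cleavage of the tertiary TES ether, under conditions known to spare trisubstituted oxiranes and lactones and too weakly acidic to rearrange the hydroperoxide.

**Compound list**

1 | (4R)-limonene 1,2-oxide (cis/trans mixture) | CC12OC1C[C@@H](CC2)C(C)=C | starting material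
2 | (3R)-6-oxo-3-(prop-1-en-2-yl)heptanal | O=CC[C@@H](CCC(C)=O)C(C)=C | intermediate
3 | (5R)-7,7-dimethoxy-5-(prop-1-en-2-yl)heptan-2-one | COC(OC)C[C@@H](CCC(C)=O)C(C)=C | intermediate
4 | diethyl (5R)-7,7-dimethoxy-5-(prop-1-en-2-yl)hept-1-en-2-yl phosphate (enol phosphate, not isolated) | COC(OC)C[C@@H](CCC(=C)OP(=O)(OCC)OCC)C(C)=C | intermediate
5 | (5R)-7,7-dimethoxy-5-(prop-1-en-2-yl)hept-1-yne | COC(OC)C[C@@H](CCC#C)C(C)=C | intermediate
6 | dimethyl[(1E,5R)-7,7-dimethoxy-2-methyl-5-(prop-1-en-2-yl)hept-1-en-1-yl]alumane (alkenylalane, not isolated) | COC(OC)C[C@@H](CC/C(C)=C/[Al](C)C)C(C)=C | intermediate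
7 | (1E,5R)-1-iodo-7,7-dimethoxy-2-methyl-5-(prop-1-en-2-yl)hept-1-ene | COC(OC)C[C@@H](CC/C(C)=C/I)C(C)=C | intermediate
8 | 3-bromobut-3-en-1-ol | OCCC(Br)=C | starting material
9 | 2-bromo-4-iodobut-1-ene | ICCC(Br)=C | intermediate
10 | (3-bromobut-3-en-1-yl)zinc iodide (not isolated) | I[Zn]CCC(Br)=C | intermediate
11 | (5E,9R)-2-bromo-11,11-dimethoxy-6-methyl-9-(prop-1-en-2-yl)undeca-1,5-diene | COC(OC)C[C@@H](CC/C(C)=C/CCC(Br)=C)C(C)=C | intermediate
12 | (3R,6E)-10-bromo-6-methyl-3-(prop-1-en-2-yl)undeca-6,10-dienal | O=CC[C@@H](CC/C(C)=C/CCC(Br)=C)C(C)=C | intermediate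
13 | (3RS,5R,8E)-12-bromo-2,8-dimethyl-5-(prop-1-en-2-yl)trideca-1,8,12-trien-3-ol (both carbinol epimers) | C=C(C)C(O)C[C@@H](CC/C(C)=C/CCC(Br)=C)C(C)=C | intermediate
14 | N,N-dimethyl-1-{[(5R,8E)-12-bromo-2,8-dimethyl-5-(prop-1-en-2-yl)trideca-1,8,12-trien-3-yl]oxy}ethen-1-amine (ketene N,O-acetal, not isolated) | C=C(N(C)C)OC(C[C@@H](CC/C(C)=C/CCC(Br)=C)C(C)=C)C(C)=C | intermediate
15 | (4E,7R,10E)-14-bromo-N,N,4,10-tetramethyl-7-(prop-1-en-2-yl)pentadeca-4,10,14-trienamide | CN(C)C(=O)CC/C(C)=C/C[C@@H](CC/C(C)=C/CCC(Br)=C)C(C)=C | intermediate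
16 | 9-{2-[(4E,7R,10E)-14-bromo-1-(dimethylamino)-4,10-dimethyl-1-oxopentadeca-4,10,14-trien-7-yl]propyl}-9-borabicyclo[3.3.1]nonane (Cα epimers, not isolated) | CN(C)C(=O)CC/C(C)=C/C[C@@H](CC/C(C)=C/CCC(Br)=C)C(C)CB1C2CCCC1CCC2 | intermediate
17 | (4E,7R,10E)-14-bromo-7-[(2RS)-1-hydroxypropan-2-yl]-N,N,4,10-tetramethylpentadeca-4,10,14-trienamide (Cα epimers) | CN(C)C(=O)CC/C(C)=C/C[C@@H](CC/C(C)=C/CCC(Br)=C)C(C)CO | intermediate
18 | (2RS)-2-[(4E,7R,10E)-14-bromo-1-(dimethylamino)-4,10-dimethyl-1-oxopentadeca-4,10,14-trien-7-yl]propanoic acid (Cα epimers) | CN(C)C(=O)CC/C(C)=C/C[C@@H](CC/C(C)=C/CCC(Br)=C)C(C)C(=O)O | intermediate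
19 | (2RS,3R)-3-({(2S,3S)-3-[3-(dimethylamino)-3-oxopropyl]-3-methyloxiran-2-yl}methyl)-5-[(2S,3S)-3-(3-bromobut-3-en-1-yl)-2-methyloxiran-2-yl]-2-methylpentanoic acid (bis-epoxy acid, present as carboxylate, not isolated) | CN(C)C(=O)CC[C@]1(C)O[C@H]1C[C@@H](CC[C@]2(C)O[C@H]2CCC(Br)=C)C(C)C(=O)O | intermediate
20 | (4S)-4-[(2R,4R,5RS)-4-{2-[(2S,3S)-3-(3-bromobut-3-en-1-yl)-2-methyloxiran-2-yl]ethyl}-5-methyl-6-oxooxan-2-yl]-4-hydroxy-N,N-dimethylpentanamide (Cα epimers) | C=C(Br)CC[C@@H]1O[C@@]1(C)CC[C@@H]1C[C@@H](OC(=O)C1C)[C@@](C)(O)CCC(=O)N(C)C | intermediate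
21 | (4S)-4-[(2R,4R,5S)-4-{2-[(2S,3S)-3-(3-bromobut-3-en-1-yl)-2-methyloxiran-2-yl]ethyl}-5-methyl-6-oxooxan-2-yl]-4-hydroxy-N,N-dimethylpentanamide | C=C(Br)CC[C@@H]1O[C@@]1(C)CC[C@@H]1C[C@@H](OC(=O)[C@H]1C)[C@@](C)(O)CCC(=O)N(C)C | intermediate
22 | (4S)-4-[(2R,4R,5S)-4-{2-[(2S,3S)-3-(3-bromobut-3-en-1-yl)-2-methyloxiran-2-yl]ethyl}-5-methyl-6-oxooxan-2-yl]-N,N-dimethyl-4-[(triethylsilyl)oxy]pentanamide | C=C(Br)CC[C@@H]1O[C@@]1(C)CC[C@@H]1C[C@@H](OC(=O)[C@H]1C)[C@@](C)(O[Si](CC)(CC)CC)CCC(=O)N(C)C | intermediate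
23 | O-[chlorobis(cyclopentadienyl)zirconio] N,N-dimethyl hemiaminal of 24 (zirconated hemiaminal, not isolated) | C=C(Br)CC[C@@H]1O[C@@]1(C)CC[C@@H]1C[C@@H](OC(=O)[C@H]1C)[C@@](C)(O[Si](CC)(CC)CC)CCC(O[Zr](Cl)(C1C=CC=C1)C1C=CC=C1)N(C)C | intermediate
24 | (4S)-4-[(2R,4R,5S)-4-{2-[(2S,3S)-3-(3-bromobut-3-en-1-yl)-2-methyloxiran-2-yl]ethyl}-5-methyl-6-oxooxan-2-yl]-4-[(triethylsilyl)oxy]pentanal | C=C(Br)CC[C@@H]1O[C@@]1(C)CC[C@@H]1C[C@@H](OC(=O)[C@H]1C)[C@@](C)(O[Si](CC)(CC)CC)CCC=O | intermediate
25 | macrocyclic allylic alcohol (4S,5S,8R,10R,11S,14S,αS): 14-membered carbocycle, C1=CH2, 4,5-oxirane (5-Me), δ-lactone across C8/C10 with α-Me, 11-Me, 11-OTES, 14-OH | C=C1CC[C@@H]2O[C@@]2(C)CC[C@@H]2C[C@@H](OC(=O)[C@H]2C)[C@@](C)(O[Si](CC)(CC)CC)CC[C@@H]1O | intermediate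
26 | C14 methanesulfonate of 25 (14S, not isolated) | C=C1CC[C@@H]2O[C@@]2(C)CC[C@@H]2C[C@@H](OC(=O)[C@H]2C)[C@@](C)(O[Si](CC)(CC)CC)CC[C@@H]1OS(C)(=O)=O | intermediate
27 | macrocyclic hydroperoxide TES ether (4S,5S,8R,10R,11S,14R,αS): as 25 but 14-OOH with inverted C14 | C=C1CC[C@@H]2O[C@@]2(C)CC[C@@H]2C[C@@H](OC(=O)[C@H]2C)[C@@](C)(O[Si](CC)(CC)CC)CC[C@H]1OO | intermediate
28 | target (4S,5S,8R,10R,11S,14R,αS): 14-membered carbocycle, C1=CH2, 4,5-oxirane (5-Me), δ-lactone across C8/C10 with α-Me, 11-Me, 11-OH, 14-OOH | C=C1CC[C@@H]2O[C@@]2(C)CC[C@@H]2C[C@@H](OC(=O)[C@H]2C)[C@@](C)(O)CC[C@H]1OO | target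

**Step count and risks**

Total step count: 18. Longest linear sequence: 17 (steps 1–4 and 6–18 from 1; step 5 is a one-step side branch).

The three steps most likely to fail:

1. Step 17 (peroxide entry). The peroxide may attack the methylene terminus (SN2′), the mesylate may eliminate to a diene, the allylic centre may ionise and lose configuration, or H2O2 may be alkylated twice. Fallback: set out from 25, form mesylate 26 as in the route, and displace it with the caesium salt of 2-methoxyprop-2-yl hydroperoxide (CsOH·H2O, DMF, 0 °C). This monoprotected peroxide nucleophile is known to alkylate secondary sulfonates by SN2, and it should give the C14-inverted peroxyketal F1. Mild hydrolysis of the ketal (AcOH–THF–H2O, rt) then releases the hydroperoxide, and the route is rejoined at 27.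

2. Step 16 (ring closure). Ring closure may lose to oligomerisation, Ni insertion into the 2-bromoalkene may be slow, or the ligand may give poor or mismatched facial selectivity at C14. Fallback: set out from 24 and close the ring with achiral CrCl2/NiCl2 in DMSO–THF at high dilution, accepting 25 together with its C14 epimer, the 14R alcohol F2. Oxidise the mixture with Dess–Martin periodinane to the macrocyclic α-methylene ketone F3. Reduce F3 under reagent control with (R)-2-methyl-CBS-oxazaborolidine and catecholborane at −78 °C, which by the CBS model (alkenyl as the large group) should give the 14S alcohol; the route is rejoined at 25.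

3. Step 12 (double epoxidation with lactonisation). Facial selectivity may be incomplete at one of the two remote alkenes, and in the aqueous medium the 10,11-oxirane may be opened by water or in the 7-endo mode at C11 during acidification. Fallback: set out from 18 and mask the acid as methyl ester F4 (TMSCHN2, MeOH–toluene). Epoxidise under the same ent-Shi conditions to the isolable bis-epoxy ester F5, which can be purified from diastereomers. Then unmask the carboxylate under anhydrous conditions with KOSiMe3 in THF (rt → 50 °C) so that only the 6-exo SN2 opening at C10 can occur; mild acid work-up rejoins the route at 20.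

**Further compounds**

F1 | step 17 | C14 (2-methoxypropan-2-yl)peroxy macrocycle TES ether (4S,5S,8R,10R,11S,14R,αS) | C=C1CC[C@@H]2O[C@@]2(C)CC[C@@H]2C[C@@H](OC(=O)[C@H]2C)[C@@](C)(O[Si](CC)(CC)CC)CC[C@H]1OOC(C)(C)OC
F2 | step 16 | C14 epimer of 25, macrocyclic allylic alcohol (4S,5S,8R,10R,11S,14R,αS) | C=C1CC[C@@H]2O[C@@]2(C)CC[C@@H]2C[C@@H](OC(=O)[C@H]2C)[C@@](C)(O[Si](CC)(CC)CC)CC[C@H]1O
F3 | step 16 | macrocyclic α-methylene ketone at C14 (4S,5S,8R,10R,11S,αS) | C=C1CC[C@@H]2O[C@@]2(C)CC[C@@H]2C[C@@H](OC(=O)[C@H]2C)[C@@](C)(O[Si](CC)(CC)CC)CCC1=O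
F4 | step 12 | methyl (2RS)-2-[(4E,7R,10E)-14-bromo-1-(dimethylamino)-4,10-dimethyl-1-oxopentadeca-4,10,14-trien-7-yl]propanoate | CN(C)C(=O)CC/C(C)=C/C[C@@H](CC/C(C)=C/CCC(Br)=C)C(C)C(=O)OC
F5 | step 12 | methyl (2RS,3R)-3-({(2S,3S)-3-[3-(dimethylamino)-3-oxopropyl]-3-methyloxiran-2-yl}methyl)-5-[(2S,3S)-3-(3-bromobut-3-en-1-yl)-2-methyloxiran-2-yl]-2-methylpentanoate | CN(C)C(=O)CC[C@]1(C)O[C@H]1C[C@@H](CC[C@]2(C)O[C@H]2CCC(Br)=C)C(C)C(=O)OC
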